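## Structural features

The target is a linear tetramer of phenylpropanoid units. Ring A (4-hydroxy-3-methoxyphenyl, free phenol) carries a 1-aryl-2-aryloxypropane-1,3-diol chain whose C2 oxygen is the 4-oxygen of ring B (3,5-dimethoxyphenyl). Ring B carries a second chain of the same kind whose C2 oxygen is the 4-oxygen of ring C (also 3,5-dimethoxy), and ring C stands at C2 of a 2,3-dihydrobenzofuran (ring D fused to the oxygen ring) bearing CH2OH at C3, OMe at C7 and an (E)-propenal at C5. The six stereocentres form three adjacent pairs, (1R,2S) anti (erythro) in each diol chain and (2R,3S) trans in the dihydrofuran; the pairs are separated by para-substituted benzene rings, so none can direct another. Fragile groups are the enal (Michael acceptor, reducible), the free phenol, and two sites that ionise to quinone methides: the 4-hydroxybenzylic carbinol on ring A and the benzylic C2–O bond of the dihydrofuran para to the ring C oxygen. The real difficulty is the two secondary alkyl aryl ether bonds to oxygens flanked by two methoxy groups, each anti to a neighbouring benzylic carbinol and each to be set in the absolute sense on its own. The key step exploits the central unit: its CH(OAr) carbon is bonded to the ring B carbinol carbon, to the ring C phenol oxygen and to a carbon that can stand at the ester level, which is the substitution pattern of a diazoacetate carbene carbon captured by a phenol and an aldehyde.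

## Logic of the disconnections

30 ⇒ 29. Four O–Si bonds are cut and no skeletal bond. Every hydroxyl except the one that reacts in the key step has to be masked, and silyl ethers allow one common release. The forward step must free a phenol para to a benzylic carbinol and leave the enal alone, so the fluoride has to be buffered.

29 ⇒ 26 + 27 (through 28). The bond between C5 of ring D and the propenal chain is cut. An alkene or conjugated aldehyde on ring D would not survive carbene chemistry or hydride, so the three carbons arrive last and masked in 27. Ring D then carries only bromine. The coupling must tolerate the free 1,3-diol of 26 and keep the E geometry, and 28 must hydrolyse under acid too weak to ionise the benzylic carbinols.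

26 ⇒ 25. The primary alcohol is taken back to the ethyl ester, the oxidation level that a diazoacetate delivers. The hydride must not provoke retro-aldol cleavage or touch the C–Br bond.

25 ⇒ 11 + 18 + 24. Two bonds on one carbon are cut: C2–C3 of the central unit and C2–O to ring C. This is the one place where the molecule falls into two halves of similar size, each holding one finished stereo-pair, plus a two-carbon piece. The forward step has to make both bonds and both central stereocentres at once. It demands that the ylide add to the aldehyde faster than it shifts a proton, that an external chiral acid impose anti and R selectivity, and that 24 carry the only free hydroxyl.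

11 ⇒ 9 (through 10). The ring B C–CHO bond is cut. A free aldehyde on ring B would compete with 2 as electrophile in the aldol, so bromine holds the place. The exchange must spare three silyl ethers.

9 ⇒ 8 ⇒ 7. Two O–Si bonds are removed and the primary alcohol is returned to the acyl oxazolidinone. The reduction must release the auxiliary without retro-aldol.

7 ⇒ 5 + 2. The carbinol C–C bond is cut (aldol retron). Both stereocentres of the pair then come from two achiral aromatic pieces under auxiliary control. The demand is an anti aldol, not the usual syn, with attack on the enolate face that gives (2R,3R).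

5 ⇒ 3 + 4 and 2 ⇒ 1. The aryl O–CH2 bond and an O–Si bond are cut; both forward steps are simple substitutions at oxygen.

24 ⇒ 22 (through 23) ⇒ 21. O–Si bonds are adjusted and the primary alcohol is taken back to the ester. The ring C phenol must be masked during carbene insertion and free only for the key step, and the C3 side chain must be at the alcohol level before the phenol is freed. The demand is cleavage of an aryl silyl ether beside an alkyl one.

21 ⇒ 19 (through 20). The C2–C3 bond of the dihydrofuran is cut (1,5 C–H insertion retron), which removes the ring and both ring stereocentres. The catalyst must distinguish the enantiotopic benzylic hydrogens, and the cis ester must equilibrate to trans without ring opening.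

19 ⇒ 17 + 18. The bond between ring D and the diazo carbon is cut, so the whole diazoacetate is attached in one step and no homologation is needed. Palladium must insert at C–I and leave C–Br.

17 ⇒ 16 + 14, 16 ⇒ 15, 14 ⇒ 13 ⇒ 12. The benzylic O–CH2 bond, the C–I bond, a C–H (alcohol to aldehyde) and an O–Si bond are cut. All forward steps are standard; the ether formation must avoid a 4-silyloxybenzyl halide.

## Other disconnections considered

Alternative 1: The cut is the C2–O bond of the dihydrofuran. In the forward sense diol A2, with the ring D-bearing carbon fixed as S and either configuration at the carbinol, would be treated with mild acid. Both epimers would ionise to the same para-quinone methide of ring C, and the ortho phenol of ring D would add to it to give trans phenol A1.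
- In its favour: the carbinol configuration need not be controlled, the trans relationship is thermodynamic, and the chemistry is ionic and well precedented. On the certainty of its key step it is better than the chosen plan.
- Against it here: it needs free phenols on rings C and D together with acid. On a large intermediate these conditions would also ionise the other benzylic carbinols, so it can only be used early, on a small fragment. The quinone methide can also be intercepted by solvent or by a second molecule.
- Comparison: structurally it makes one C–O bond and sets one stereocentre relative to one already present, and does nothing for the central unit. As a way to reach the equivalent of 24 it would take about as many steps as steps 7–14 (an equal). As the strategy-carrying step it would leave the B–C ether and two stereocentres to alkylation, auxiliary aldol and reduction on the most advanced material, one operation more than steps 15–16 and with a stoichiometric auxiliary.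

Alternative 2: The cuts are the ring D–C3 bond and the CH2–O bond. Iodide A4, an enantioenriched branched allyl aryl ether, would be reduced by single-electron transfer to an aryl radical. This would cyclise 5-exo-trig onto the vinyl group, and TEMPO would trap the primary radical to give A3.
- In its favour: ring D starts with its aldehyde in place, so the enal would come from a two-carbon olefination without late palladium chemistry (better than the bromide handle of the chosen plan). The CH2O carbon is also formed at the right oxidation level (better, no ester reduction).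
- Against it here: the trans preference rests on a modest conformational bias in the cyclisation transition state, not on catalyst or thermodynamic control. The aryl radical can abstract the doubly activated C2–H, which would erode C2. The N–O bond needs a separate reductive cleavage. The aldehyde on ring D of A3 would compete as electrophile in a three-component union and would have to be masked. Making A4 requires branched-selective allylic etherification with a phenol substituted at both ortho positions.
- Comparison: it forms one C–C and one C–O bond and one ring, with one new stereocentre; the mechanism is radical, not carbene. The step count to the ring is about equal to that of steps 7–14, but stereocontrol is judged less secure than in step 12, and the central unit is not addressed.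

Alternative 3: The cut is the C2–C3 bond of the dihydrofuran. Diazo ester A6 with Rh2(S-PTTL)4 would insert into the benzylic C–H of the ortho benzyl ether, and methoxide would epimerise C3 to give trans ester A5.
- In its favour: it has the closest precedent for this ring type, sets C2 by catalyst control and C3 thermodynamically, and has a short route to the carbene precursor. The chosen route adopts this very reaction in step 12 (19 to 21, as the ethyl ester), so on the ring itself the two plans are equal. On mechanistic security this step is better than the ylide trapping of step 15.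
- Against it as the strategy-defining step: it makes one skeletal bond and one ring and leaves the B–C junction untouched. A synthesis centred on it would grow the chain from A5 by successive auxiliary aldols, with the longest sequence about one step longer and two stoichiometric auxiliaries on advanced material. Methoxide may also cleave the aryl silyl ether of A5, exposing a phenoxide para to C2 beside an enolisable ester, which invites ring opening; step 12 therefore uses DBU.
- Comparison: a concerted C–H insertion making one bond, against a stepwise ylide aldol making two bonds and two stereocentres while joining two fragments of similar size. The alternative wins on certainty and the chosen plan on convergence.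

Key step: step 15

Remarks on the chemistry:
- Assumption: 3, 4, 15, 27, Rh2(S-PTTL)4 and the phosphoric acid of step 15 are taken as purchasable.
- Assumption: the sense of induction of the phosphoric acid in step 15 cannot be predicted for this new substrate combination; the antipode that gives the new carbinol of 25 as 3R is meant.
- Check of the structures: the descriptors of 11, 24 and 25 were re-derived and agree with the target, so no correction is needed. The new aryloxy carbon is R in ester 25 and S in diol 26 only because the CIP priorities change.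
- Design of the precursors: the skeletons of 11 and 24 are kept. The formyl group of 11 is introduced last from a bromide. Ring D keeps bromine, which is inert to carbene and acid and distinct from the iodide used in step 11. The C3 side chain of 24 is at the silyl ether level, so that no enolisable ester sits beside the free ring C phenol.

Step 1
Reactants: 1 vanillin
Product: 2 3-methoxy-4-(triisopropylsilyloxy)benzaldehyde
Conditions: TIPSCl, imidazole, DMF, rt
Reagents that add atoms: triisopropylsilyl chloride, CC(C)[Si](Cl)(C(C)C)C(C)C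
Why: Imidazole-promoted O-silylation of the phenol; the triisopropylsilyl ether should survive organolithium, hydride and mild aqueous base and leave with fluoride at the end.

Step 2
Reactants: 3 4-bromo-2,6-dimethoxyphenol; 4 (S)-4-benzyl-3-(chloroacetyl)oxazolidin-2-one
Product: 5 (S)-4-benzyl-3-[(4-bromo-2,6-dimethoxyphenoxy)acetyl]oxazolidin-2-one
Conditions: K2CO3, NaI (cat.), acetone, rt to 40 °C
Reagents that add atoms: none
Why: Williamson ether synthesis; the hindered phenoxide should displace the activated alpha-halide (iodide catalysis) faster than it attacks the imide carbonyl.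

Step 3
Reactants: 5 (S)-4-benzyl-3-[(4-bromo-2,6-dimethoxyphenoxy)acetyl]oxazolidin-2-one; 2 3-methoxy-4-(triisopropylsilyloxy)benzaldehyde
Product: 7 (S)-4-benzyl-3-[(2R,3R)-2-(4-bromo-2,6-dimethoxyphenoxy)-3-hydroxy-3-(3-methoxy-4-triisopropylsilyloxyphenyl)propanoyl]oxazolidin-2-one, via trimethylsilyl ether 6 (not isolated)
Conditions: MgCl2 (20 mol %), Et3N, TMSCl, EtOAc, rt; then 1 M HCl/THF, 0 °C
Reagents that add atoms: none
Why: Magnesium halide-catalysed direct anti-aldol of an N-acyloxazolidinone (Evans auxiliary) with a non-enolisable aromatic aldehyde; the magnesium-chelated (Z)-enolate should be attacked on the face away from the benzyl group, which sets C2 (R), and the boat-like transition state places aryloxy and aryl anti, which sets C3 (R). Silylation of the aldolate turns the metal over and blocks retro-aldol, and brief dilute acid removes the trimethylsilyl group.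

Step 4
Reactants: 7 (S)-4-benzyl-3-[(2R,3R)-2-(4-bromo-2,6-dimethoxyphenoxy)-3-hydroxy-3-(3-methoxy-4-triisopropylsilyloxyphenyl)propanoyl]oxazolidin-2-one
Product: 8 (1R,2S)-2-(4-bromo-2,6-dimethoxyphenoxy)-1-(3-methoxy-4-triisopropylsilyloxyphenyl)propane-1,3-diol
Conditions: LiBH4, H2O (1 equiv), Et2O/THF, 0 °C
Reagents that add atoms: none
Why: Reductive cleavage of the imide by LiBH4 should give the primary alcohol and return the auxiliary; neither stereocentre is touched, and the aryloxy carbon becomes S only by change of CIP priority.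

Step 5
Reactants: 8 (1R,2S)-2-(4-bromo-2,6-dimethoxyphenoxy)-1-(3-methoxy-4-triisopropylsilyloxyphenyl)propane-1,3-diol
Product: 9 (1R,2S)-2-(4-bromo-2,6-dimethoxyphenoxy)-1,3-bis(tert-butyldimethylsilyloxy)-1-(3-methoxy-4-triisopropylsilyloxyphenyl)propane
Conditions: TBSOTf, 2,6-lutidine, CH2Cl2, −78 to 0 °C
Reagents that add atoms: tert-butyldimethylsilyl triflate, CC(C)(C)[Si](C)(C)OS(=O)(=O)C(F)(F)F
Why: O-silylation with the silyl triflate and a hindered pyridine base should cover the hindered benzylic and the primary hydroxyl together at low temperature, without ionising the electron-rich benzylic position.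

Step 6
Reactants: 9 (1R,2S)-2-(4-bromo-2,6-dimethoxyphenoxy)-1,3-bis(tert-butyldimethylsilyloxy)-1-(3-methoxy-4-triisopropylsilyloxyphenyl)propane
Product: 11 4-{[(1R,2S)-1,3-bis(tert-butyldimethylsilyloxy)-1-(3-methoxy-4-triisopropylsilyloxyphenyl)propan-2-yl]oxy}-3,5-dimethoxybenzaldehyde, via aryllithium 10 (not isolated)
Conditions: n-BuLi, THF, −78 °C; DMF, −78 to 0 °C; H2O
Reagents that add atoms: N,N-dimethylformamide, CN(C)C=O
Why: Bromine–lithium exchange followed by formylation with DMF; the exchange at −78 °C is faster than attack on silicon or ortho-metalation, and the aldehyde appears only now because it would have competed as electrophile in step 3.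

Step 7
Reactants: 12 syringaldehyde
Product: 13 4-(tert-butyldimethylsilyloxy)-3,5-dimethoxybenzaldehyde
Conditions: TBSCl, imidazole, DMAP (cat.), DMF, rt
Reagents that add atoms: tert-butyldimethylsilyl chloride, CC(C)(C)[Si](C)(C)Cl
Why: O-silylation of the hindered phenol; the aryl silyl ether masks ring C oxygen through carbene chemistry and can later be cleaved beside an alkyl silyl ether.

Step 8
Reactants: 13 4-(tert-butyldimethylsilyloxy)-3,5-dimethoxybenzaldehyde
Product: 14 [4-(tert-butyldimethylsilyloxy)-3,5-dimethoxyphenyl]methanol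
Conditions: NaBH4, THF/EtOH, 0 °C
Reagents that add atoms: none
Why: Borohydride reduction of the aldehyde; short reaction at 0 °C should leave the aryl silyl ether in place.

Step 9
Reactants: 15 4-bromo-2-methoxyphenol
Product: 16 4-bromo-2-iodo-6-methoxyphenol
Conditions: NIS, TsOH (cat.), MeCN, rt
Reagents that add atoms: N-iodosuccinimide, O=C1CCC(=O)N1I
Why: Electrophilic aromatic iodination; the hydroxyl is the strongest director, its para position is blocked by bromine, so iodine should enter the single free ortho position.

Step 10
Reactants: 16 4-bromo-2-iodo-6-methoxyphenol; 14 [4-(tert-butyldimethylsilyloxy)-3,5-dimethoxyphenyl]methanol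
Product: 17 5-bromo-1-iodo-3-methoxy-2-{[4-(tert-butyldimethylsilyloxy)-3,5-dimethoxybenzyl]oxy}benzene
Conditions: PPh3, DIAD, THF, 0 °C to rt
Reagents that add atoms: none
Why: Mitsunobu etherification of an acidic phenol with a primary benzylic alcohol; it avoids the unstable 4-silyloxybenzyl halide.

Step 11
Reactants: 17 5-bromo-1-iodo-3-methoxy-2-{[4-(tert-butyldimethylsilyloxy)-3,5-dimethoxybenzyl]oxy}benzene; 18 ethyl diazoacetate
Product: 19 ethyl 2-{5-bromo-3-methoxy-2-[4-(tert-butyldimethylsilyloxy)-3,5-dimethoxybenzyloxy]phenyl}-2-diazoacetate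
Conditions: Pd(PPh3)4 (5 mol %), Ag2CO3, Et3N, toluene, rt
Reagents that add atoms: none
Why: Palladium-catalysed cross-coupling of an aryl iodide with ethyl diazoacetate, which arylates the diazo carbon and keeps the diazo group; at room temperature zerovalent palladium should insert into C–I far faster than into C–Br.

Step 12
Reactants: 19 ethyl 2-{5-bromo-3-methoxy-2-[4-(tert-butyldimethylsilyloxy)-3,5-dimethoxybenzyloxy]phenyl}-2-diazoacetate
Product: 21 ethyl (2R,3R)-trans-5-bromo-2-[4-(tert-butyldimethylsilyloxy)-3,5-dimethoxyphenyl]-7-methoxy-2,3-dihydrobenzofuran-3-carboxylate, via cis ester 20 (not isolated)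
Conditions: Rh2(S-PTTL)4 (1 mol %), toluene, −60 °C; then DBU, MeCN, 40 °C
Reagents that add atoms: none
Why: Intramolecular benzylic C–H insertion of a donor/acceptor rhodium carbene (1,5-insertion closing the five-membered ring); the chiral carboxylate ligands of the divalent rhodium dimer select between the enantiotopic benzylic hydrogens and should set C2 (R), giving the cis ester kinetically as in the closest precedents with 2-benzyloxyphenyl diazoacetates. DBU then equilibrates the acidic C3 to the more stable trans ester without a nucleophile that would cleave the aryl silyl ether.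

Step 13
Reactants: 21 ethyl (2R,3R)-trans-5-bromo-2-[4-(tert-butyldimethylsilyloxy)-3,5-dimethoxyphenyl]-7-methoxy-2,3-dihydrobenzofuran-3-carboxylate
Product: 22 [(2R,3S)-5-bromo-2-(4-tert-butyldimethylsilyloxy-3,5-dimethoxyphenyl)-7-methoxy-2,3-dihydrobenzofuran-3-yl]methanol
Conditions: i-Bu2AlH, CH2Cl2, −78 to 0 °C; Rochelle salt
Reagents that add atoms: none
Why: Hydride reduction of the ester to the primary alcohol removes the acidic C3–H and so locks the trans relationship; C3 becomes S only by change of CIP priority.

Step 14
Reactants: 22 [(2R,3S)-5-bromo-2-(4-tert-butyldimethylsilyloxy-3,5-dimethoxyphenyl)-7-methoxy-2,3-dihydrobenzofuran-3-yl]methanol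
Product: 24 4-[(2R,3S)-5-bromo-3-(tert-butyldimethylsilyloxymethyl)-7-methoxy-2,3-dihydrobenzofuran-2-yl]-2,6-dimethoxyphenol, via bis-silyl ether 23 (not isolated)
Conditions: TBSCl, imidazole, DMF, rt; then MeOH, K2CO3, rt
Reagents that add atoms: tert-butyldimethylsilyl chloride, CC(C)(C)[Si](C)(C)Cl
Why: O-silylation of the primary alcohol followed by selective methanolysis of the aryl silyl ether; phenoxide is a far better leaving group from silicon than alkoxide, so the alkyl silyl ether should stay.

Step 15
Reactants: 11 4-{[(1R,2S)-1,3-bis(tert-butyldimethylsilyloxy)-1-(3-methoxy-4-triisopropylsilyloxyphenyl)propan-2-yl]oxy}-3,5-dimethoxybenzaldehyde; 18 ethyl diazoacetate; 24 4-[(2R,3S)-5-bromo-3-(tert-butyldimethylsilyloxymethyl)-7-methoxy-2,3-dihydrobenzofuran-2-yl]-2,6-dimethoxyphenol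
Product: 25 ethyl (2R,3R)-3-hydroxy-2-(ring C aryloxy of 24)-3-(ring B aryl of 11)propanoate, the full silyl-protected skeleton with bromine on ring D
Conditions: Rh2(OAc)4 (2 mol %), TRIP [3,3'-bis(2,4,6-triisopropylphenyl)-1,1'-binaphthyl-2,2'-diyl hydrogen phosphate] (10 mol %, the antipode giving 25), 4 Å MS, CH2Cl2, −10 °C, 18 added over 4 h
Reagents that add atoms: none
Why: Proposed new method: Rh2(OAc)4 (divalent rhodium) decomposes 18 to an electrophilic carbene, the ring C phenol of 24 (the only O–H in the flask) adds to it, and the resulting rhodium-associated oxonium ylide behaves as the (Z)-enol of an aryloxyacetate; the chiral phosphoric acid holds this enol through P=O···H–O and the ring B aldehyde of 11 through P–O–H···O=C, and C–C bond formation in that assembly must outrun the 1,2-proton shift that would give the plain aryloxyacetate. The closest known reaction type is the three-component coupling of aryl diazoacetates, alcohols or water and aldehydes or imines under Rh2(OAc)4 with a chiral Brønsted or Lewis acid (trapping of protic oxonium ylides); a hindered phenol as ylide donor together with an acceptor-only diazo ester is the untested part. No ring is closed: the step makes the C2–O bond to ring C and the C2–C3 bond of the central unit. C3 (R) is fixed by the aldehyde face that the acid-bound enol can reach inside the chiral pocket, and C2 (R) by the enol face and the anti arrangement that the doubly hydrogen-bonded transition state should prefer; the stereocentres already present in 11 and 24 sit para to the reacting groups and should exert little bias, so the acid is expected to control both. The step needs carbene capture by O–H in preference to carbonyl oxygen, silyl ether oxygen or electron-rich arene, which the single free hydroxyl of 24 and slow addition of 18 secure. It needs aldol trapping faster than proton transfer, which is helped by a non-enolisable aldehyde whose 4-oxygen is twisted out of conjugation by the flanking methoxy groups (so it is about as electrophilic as benzaldehyde), by low temperature and by molecular sieves. The aryl bromide and all four silyl ethers are inert to both catalysts, and a reversible acid opening of the dihydrofuran of 24 through the ring C quinone methide would re-close to the same trans isomer because C3 is fixed.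

Step 16
Reactants: 25 ethyl (2R,3R)-3-hydroxy-2-(ring C aryloxy of 24)-3-(ring B aryl of 11)propanoate
Product: 26 the corresponding (1R,2S)-1-(ring B aryl)-2-(ring C aryloxy)propane-1,3-diol, silyl ethers and bromine unchanged
Conditions: LiBH4, MeOH (3 equiv), THF, 0 °C to rt
Reagents that add atoms: none
Why: Chemoselective borohydride reduction of the alpha-aryloxy ester to the primary alcohol; the mildly basic medium should not cause retro-aldol, and the aryl bromide and silyl ethers are inert. The descriptor of the aryloxy carbon changes from R to S by priority only.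

Step 17
Reactants: 26 the (1R,2S)-diol bearing bromine on ring D; 27 (E)-2-(3,3-diethoxyprop-1-en-1-yl)-4,4,5,5-tetramethyl-1,3,2-dioxaborolane
Product: 29 silyl-protected (E)-enal (propenal at C5 of ring D, central diol free), via diethyl acetal 28 (not isolated)
Conditions: Pd(dppf)Cl2 (5 mol %), K2CO3, 1,4-dioxane/H2O, 70 °C; then 1 M HCl, THF, 0 °C
Reagents that add atoms: water, O
Why: Suzuki–Miyaura coupling of the aryl bromide with an alkenylboronate proceeds with retention of alkene geometry and tolerates free hydroxyls; the allylic, aryl-conjugated acetal hydrolyses in cold dilute acid that should not ionise the benzylic carbinols.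

Step 18
Reactants: 29 silyl-protected (E)-enal
Product: 30 (E)-3-[(2R,3S)-2-{4-[(1R,2S)-1,3-dihydroxy-1-(4-{[(1R,2S)-1,3-dihydroxy-1-(4-hydroxy-3-methoxyphenyl)propan-2-yl]oxy}-3,5-dimethoxyphenyl)propan-2-yl]oxy-3,5-dimethoxyphenyl}-3-(hydroxymethyl)-7-methoxy-2,3-dihydrobenzofuran-5-yl]prop-2-enal (CNP0192639.1)
Conditions: Bu4NF, AcOH (1:1), THF, 0 °C to rt
Reagents that add atoms: none
Why: Fluoride-mediated cleavage of all four silyl ethers; buffering with acetic acid keeps the medium near neutral, so the enal and the phenolic benzylic carbinol of ring A should see neither strong base nor acid.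

Compound list

1 | vanillin | COc1cc(C=O)ccc1O | starting material
2 | 3-methoxy-4-(triisopropylsilyloxy)benzaldehyde | COc1cc(C=O)ccc1O[Si](C(C)C)(C(C)C)C(C)C | intermediate
3 | 4-bromo-2,6-dimethoxyphenol | COc1cc(Br)cc(OC)c1O | starting material
4 | (S)-4-benzyl-3-(chloroacetyl)oxazolidin-2-one | O=C(CCl)N1[C@@H](Cc2ccccc2)COC1=O | starting material
5 | (S)-4-benzyl-3-[(4-bromo-2,6-dimethoxyphenoxy)acetyl]oxazolidin-2-one | COc1cc(Br)cc(OC)c1OCC(=O)N1[C@@H](Cc2ccccc2)COC1=O | intermediate
6 | O-trimethylsilyl ether of 7 | COc1cc([C@@H](O[Si](C)(C)C)[C@H](C(=O)N3[C@@H](Cc4ccccc4)COC3=O)Oc2c(OC)cc(Br)cc2OC)ccc1O[Si](C(C)C)(C(C)C)C(C)C | intermediate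
7 | (S)-4-benzyl-3-[(2R,3R)-2-(4-bromo-2,6-dimethoxyphenoxy)-3-hydroxy-3-(3-methoxy-4-triisopropylsilyloxyphenyl)propanoyl]oxazolidin-2-one | COc1cc([C@@H](O)[C@H](C(=O)N3[C@@H](Cc4ccccc4)COC3=O)Oc2c(OC)cc(Br)cc2OC)ccc1O[Si](C(C)C)(C(C)C)C(C)C | intermediate
8 | (1R,2S)-2-(4-bromo-2,6-dimethoxyphenoxy)-1-(3-methoxy-4-triisopropylsilyloxyphenyl)propane-1,3-diol | COc1cc([C@@H](O)[C@H](CO)Oc2c(OC)cc(Br)cc2OC)ccc1O[Si](C(C)C)(C(C)C)C(C)C | intermediate
9 | (1R,2S)-2-(4-bromo-2,6-dimethoxyphenoxy)-1,3-bis(tert-butyldimethylsilyloxy)-1-(3-methoxy-4-triisopropylsilyloxyphenyl)propane | COc1cc([C@@H](O[Si](C)(C)C(C)(C)C)[C@H](CO[Si](C)(C)C(C)(C)C)Oc2c(OC)cc(Br)cc2OC)ccc1O[Si](C(C)C)(C(C)C)C(C)C | intermediate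
10 | aryllithium from 9 (lithium in place of bromine) | COc1cc([C@@H](O[Si](C)(C)C(C)(C)C)[C@H](CO[Si](C)(C)C(C)(C)C)Oc2c(OC)cc([Li])cc2OC)ccc1O[Si](C(C)C)(C(C)C)C(C)C | intermediate
11 | 4-{[(1R,2S)-1,3-bis(tert-butyldimethylsilyloxy)-1-(3-methoxy-4-triisopropylsilyloxyphenyl)propan-2-yl]oxy}-3,5-dimethoxybenzaldehyde | COc1cc([C@@H](O[Si](C)(C)C(C)(C)C)[C@H](CO[Si](C)(C)C(C)(C)C)Oc2c(OC)cc(C=O)cc2OC)ccc1O[Si](C(C)C)(C(C)C)C(C)C | intermediate
12 | syringaldehyde | COc1cc(C=O)cc(OC)c1O | starting material
13 | 4-(tert-butyldimethylsilyloxy)-3,5-dimethoxybenzaldehyde | COc1cc(C=O)cc(OC)c1O[Si](C)(C)C(C)(C)C | intermediate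
14 | [4-(tert-butyldimethylsilyloxy)-3,5-dimethoxyphenyl]methanol | COc1cc(CO)cc(OC)c1O[Si](C)(C)C(C)(C)C | intermediate
15 | 4-bromo-2-methoxyphenol | COc1cc(Br)ccc1O | starting material
16 | 4-bromo-2-iodo-6-methoxyphenol | COc1cc(Br)cc(I)c1O | intermediate
17 | 5-bromo-1-iodo-3-methoxy-2-{[4-(tert-butyldimethylsilyloxy)-3,5-dimethoxybenzyl]oxy}benzene | COc1cc(Br)cc(I)c1OCc1cc(OC)c(O[Si](C)(C)C(C)(C)C)c(OC)c1 | intermediate
18 | ethyl diazoacetate | CCOC(=O)C=[N+]=[N-] | starting material
19 | ethyl 2-{5-bromo-3-methoxy-2-[4-(tert-butyldimethylsilyloxy)-3,5-dimethoxybenzyloxy]phenyl}-2-diazoacetate | CCOC(=O)C(=[N+]=[N-])c1cc(Br)cc(OC)c1OCc1cc(OC)c(O[Si](C)(C)C(C)(C)C)c(OC)c1 | intermediate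
20 | ethyl (2R,3S)-cis-5-bromo-2-[4-(tert-butyldimethylsilyloxy)-3,5-dimethoxyphenyl]-7-methoxy-2,3-dihydrobenzofuran-3-carboxylate | COc1cc([C@@H]2Oc3c(OC)cc(Br)cc3[C@@H]2C(=O)OCC)cc(OC)c1O[Si](C)(C)C(C)(C)C | intermediate
21 | ethyl (2R,3R)-trans-5-bromo-2-[4-(tert-butyldimethylsilyloxy)-3,5-dimethoxyphenyl]-7-methoxy-2,3-dihydrobenzofuran-3-carboxylate | COc1cc([C@@H]2Oc3c(OC)cc(Br)cc3[C@H]2C(=O)OCC)cc(OC)c1O[Si](C)(C)C(C)(C)C | intermediate
22 | [(2R,3S)-5-bromo-2-(4-tert-butyldimethylsilyloxy-3,5-dimethoxyphenyl)-7-methoxy-2,3-dihydrobenzofuran-3-yl]methanol | COc1cc([C@@H]2Oc3c(OC)cc(Br)cc3[C@H]2CO)cc(OC)c1O[Si](C)(C)C(C)(C)C | intermediate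
23 | tert-butyldimethylsilyl ether of 22 (bis-silyl ether) | COc1cc([C@@H]2Oc3c(OC)cc(Br)cc3[C@H]2CO[Si](C)(C)C(C)(C)C)cc(OC)c1O[Si](C)(C)C(C)(C)C | intermediate
24 | 4-[(2R,3S)-5-bromo-3-(tert-butyldimethylsilyloxymethyl)-7-methoxy-2,3-dihydrobenzofuran-2-yl]-2,6-dimethoxyphenol | COc1cc([C@@H]2Oc3c(OC)cc(Br)cc3[C@H]2CO[Si](C)(C)C(C)(C)C)cc(OC)c1O | intermediate
25 | ethyl (2R,3R)-2-{4-[(2R,3S)-5-bromo-3-(tert-butyldimethylsilyloxymethyl)-7-methoxy-2,3-dihydrobenzofuran-2-yl]-2,6-dimethoxyphenoxy}-3-hydroxy-3-(4-{[(1R,2S)-1,3-bis(tert-butyldimethylsilyloxy)-1-(3-methoxy-4-triisopropylsilyloxyphenyl)propan-2-yl]oxy}-3,5-dimethoxyphenyl)propanoate | COc1cc([C@@H](O[Si](C)(C)C(C)(C)C)[C@H](CO[Si](C)(C)C(C)(C)C)Oc2c(OC)cc([C@@H](O)[C@H](C(=O)OCC)Oc3c(OC)cc([C@@H]4Oc5c(OC)cc(Br)cc5[C@H]4CO[Si](C)(C)C(C)(C)C)cc3OC)cc2OC)ccc1O[Si](C(C)C)(C(C)C)C(C)C | intermediate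
26 | (1R,2S)-propane-1,3-diol from reduction of the ester of 25 | COc1cc([C@@H](O[Si](C)(C)C(C)(C)C)[C@H](CO[Si](C)(C)C(C)(C)C)Oc2c(OC)cc([C@@H](O)[C@H](CO)Oc3c(OC)cc([C@@H]4Oc5c(OC)cc(Br)cc5[C@H]4CO[Si](C)(C)C(C)(C)C)cc3OC)cc2OC)ccc1O[Si](C(C)C)(C(C)C)C(C)C | intermediate
27 | (E)-2-(3,3-diethoxyprop-1-en-1-yl)-4,4,5,5-tetramethyl-1,3,2-dioxaborolane | CCOC(OCC)/C=C/B1OC(C)(C)C(C)(C)O1 | starting material
28 | diethyl acetal of 29 | COc1cc([C@@H](O[Si](C)(C)C(C)(C)C)[C@H](CO[Si](C)(C)C(C)(C)C)Oc2c(OC)cc([C@@H](O)[C@H](CO)Oc3c(OC)cc([C@@H]4Oc5c(OC)cc(/C=C/C(OCC)OCC)cc5[C@H]4CO[Si](C)(C)C(C)(C)C)cc3OC)cc2OC)ccc1O[Si](C(C)C)(C(C)C)C(C)C | intermediate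
29 | silyl-protected (E)-enal (target with three tert-butyldimethylsilyl ethers and one triisopropylsilyl ether) | COc1cc([C@@H](O[Si](C)(C)C(C)(C)C)[C@H](CO[Si](C)(C)C(C)(C)C)Oc2c(OC)cc([C@@H](O)[C@H](CO)Oc3c(OC)cc([C@@H]4Oc5c(OC)cc(/C=C/C=O)cc5[C@H]4CO[Si](C)(C)C(C)(C)C)cc3OC)cc2OC)ccc1O[Si](C(C)C)(C(C)C)C(C)C | intermediate
30 | CNP0192639.1 | COc1cc([C@@H](O)[C@H](CO)Oc2c(OC)cc([C@@H](O)[C@H](CO)Oc3c(OC)cc([C@@H]4Oc5c(OC)cc(/C=C/C=O)cc5[C@H]4CO)cc3OC)cc2OC)ccc1O | target

Total step count: 18. Longest linear sequence: 11 steps (steps 7, 8, 10, 11, 12, 13, 14, 15, 16, 17, 18, from 12).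

Steps least certain to work

Step 15 (proposed new method). The most likely failure is proton transfer within the ylide before it reaches the aldehyde, which would end in simple O–H insertion; an acceptor-only carbene gives a short-lived ylide and the aldehyde is only moderately activated by a Brønsted acid. Carbene dimerisation, weak facial control and weak or wrong anti control by the acid are the next risks. The fallback uses known chemistry and sets out from 24 and 11. Phenol 24 would be alkylated with 4 (K2CO3, NaI, acetone) to the aryloxyacetyl imide F1. The magnesium halide-catalysed anti-aldol of step 3 (MgCl2, Et3N, TMSCl, EtOAc) with aldehyde 11 would give the trimethylsilyl ether F2, and dilute acid the anti-aldol imide F3. LiBH4 would then cleave the auxiliary and give diol 26, where the route is rejoined.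

Step 3. The most likely failure is attack on the wrong enolate face or loss of the anti preference, because the 2,6-dimethoxyphenoxy group offers magnesium a competing chelate; the electron-rich aldehyde may also add slowly. The fallback sets out from 3 and uses the boron-mediated syn aldol, the established mode for aryloxyacetyl imides, followed by inversion of the carbinol.
- Alkylation of 3 with the mirror-image chloroacetyl oxazolidinone would give the (R)-imide F4.
- Bu2BOTf, i-Pr2NEt and 2 (CH2Cl2, −78 to 0 °C) would give the syn adduct F5, (2R,3S).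
- LiBH4 would give the threo diol F6, and TBSCl with imidazole the primary silyl ether F7.
- Mitsunobu reaction with 4-nitrobenzoic acid would invert the carbinol to the 4-nitrobenzoate F8, and K2CO3 in MeOH at 0 °C would free the erythro alcohol F9.
- TBSOTf and 2,6-lutidine would convert F9 into 9.

Step 11. The most likely failure is decomposition of the diazo compound at palladium (dimerisation, reduction) together with slow oxidative addition at an iodide flanked by an ortho alkoxy group. The fallback sets out from 17 and separates the two tasks. Cross-coupling of 17 with the Reformatsky reagent BrZnCH2CO2Et (Pd(PPh3)4, THF, 50 °C) would give the arylacetate F10, and Regitz diazo transfer (4-acetamidobenzenesulfonyl azide, DBU, MeCN) would return to 19.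

Step 12. The insertion has close precedent. The likelier failure is in the second half: base-induced opening of the dihydrofuran from the ester enolate, or loss of the aryl silyl ether, during equilibration with DBU. The ethyl ester may also lower enantioselection. The fallback epimerises at the aldehyde level, where a weak amine suffices. It sets out from 20, isolated without DBU.
- i-Bu2AlH would reduce 20 to the cis alcohol F11.
- Dess–Martin periodinane (NaHCO3, CH2Cl2) would give the cis aldehyde F12.
- Et3N in CH2Cl2 would equilibrate it to the trans aldehyde F13.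
- NaBH4 would return to 22.

Further compounds

F1 | step 15 | (S)-4-benzyl-3-({4-[(2R,3S)-5-bromo-3-(tert-butyldimethylsilyloxymethyl)-7-methoxy-2,3-dihydrobenzofuran-2-yl]-2,6-dimethoxyphenoxy}acetyl)oxazolidin-2-one | COc1cc([C@@H]2Oc3c(OC)cc(Br)cc3[C@H]2CO[Si](C)(C)C(C)(C)C)cc(OC)c1OCC(=O)N1[C@@H](Cc2ccccc2)COC1=O
F2 | step 15 | O-trimethylsilyl ether of F3 | COc1cc([C@@H](O[Si](C)(C)C(C)(C)C)[C@H](CO[Si](C)(C)C(C)(C)C)Oc2c(OC)cc([C@@H](O[Si](C)(C)C)[C@H](C(=O)N6[C@@H](Cc7ccccc7)COC6=O)Oc3c(OC)cc([C@@H]4Oc5c(OC)cc(Br)cc5[C@H]4CO[Si](C)(C)C(C)(C)C)cc3OC)cc2OC)ccc1O[Si](C(C)C)(C(C)C)C(C)C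
F3 | step 15 | (2R,3R)-anti-aldol imide, the analogue of 25 with the (S)-4-benzyloxazolidin-2-one in place of ethoxy | COc1cc([C@@H](O[Si](C)(C)C(C)(C)C)[C@H](CO[Si](C)(C)C(C)(C)C)Oc2c(OC)cc([C@@H](O)[C@H](C(=O)N6[C@@H](Cc7ccccc7)COC6=O)Oc3c(OC)cc([C@@H]4Oc5c(OC)cc(Br)cc5[C@H]4CO[Si](C)(C)C(C)(C)C)cc3OC)cc2OC)ccc1O[Si](C(C)C)(C(C)C)C(C)C
F4 | step 3 | (R)-4-benzyl-3-[(4-bromo-2,6-dimethoxyphenoxy)acetyl]oxazolidin-2-one | COc1cc(Br)cc(OC)c1OCC(=O)N1[C@H](Cc2ccccc2)COC1=O
F5 | step 3 | (R)-4-benzyl-3-[(2R,3S)-2-(4-bromo-2,6-dimethoxyphenoxy)-3-hydroxy-3-(3-methoxy-4-triisopropylsilyloxyphenyl)propanoyl]oxazolidin-2-one | COc1cc([C@H](O)[C@H](C(=O)N3[C@H](Cc4ccccc4)COC3=O)Oc2c(OC)cc(Br)cc2OC)ccc1O[Si](C(C)C)(C(C)C)C(C)C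
F6 | step 3 | (1S,2S)-2-(4-bromo-2,6-dimethoxyphenoxy)-1-(3-methoxy-4-triisopropylsilyloxyphenyl)propane-1,3-diol | COc1cc([C@H](O)[C@H](CO)Oc2c(OC)cc(Br)cc2OC)ccc1O[Si](C(C)C)(C(C)C)C(C)C
F7 | step 3 | (1S,2S)-2-(4-bromo-2,6-dimethoxyphenoxy)-3-(tert-butyldimethylsilyloxy)-1-(3-methoxy-4-triisopropylsilyloxyphenyl)propan-1-ol | COc1cc([C@H](O)[C@H](CO[Si](C)(C)C(C)(C)C)Oc2c(OC)cc(Br)cc2OC)ccc1O[Si](C(C)C)(C(C)C)C(C)C
F8 | step 3 | (1R,2S)-2-(4-bromo-2,6-dimethoxyphenoxy)-3-(tert-butyldimethylsilyloxy)-1-(3-methoxy-4-triisopropylsilyloxyphenyl)propyl 4-nitrobenzoate | COc1cc([C@@H](OC(=O)c3ccc(cc3)[N+](=O)[O-])[C@H](CO[Si](C)(C)C(C)(C)C)Oc2c(OC)cc(Br)cc2OC)ccc1O[Si](C(C)C)(C(C)C)C(C)C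
F9 | step 3 | (1R,2S)-2-(4-bromo-2,6-dimethoxyphenoxy)-3-(tert-butyldimethylsilyloxy)-1-(3-methoxy-4-triisopropylsilyloxyphenyl)propan-1-ol | COc1cc([C@@H](O)[C@H](CO[Si](C)(C)C(C)(C)C)Oc2c(OC)cc(Br)cc2OC)ccc1O[Si](C(C)C)(C(C)C)C(C)C
F10 | step 11 | ethyl 2-{5-bromo-3-methoxy-2-[4-(tert-butyldimethylsilyloxy)-3,5-dimethoxybenzyloxy]phenyl}acetate | CCOC(=O)Cc1cc(Br)cc(OC)c1OCc1cc(OC)c(O[Si](C)(C)C(C)(C)C)c(OC)c1
F11 | step 12 | [(2R,3R)-cis-5-bromo-2-(4-tert-butyldimethylsilyloxy-3,5-dimethoxyphenyl)-7-methoxy-2,3-dihydrobenzofuran-3-yl]methanol | COc1cc([C@@H]2Oc3c(OC)cc(Br)cc3[C@@H]2CO)cc(OC)c1O[Si](C)(C)C(C)(C)C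
F12 | step 12 | (2R,3S)-cis-5-bromo-2-(4-tert-butyldimethylsilyloxy-3,5-dimethoxyphenyl)-7-methoxy-2,3-dihydrobenzofuran-3-carbaldehyde | COc1cc([C@@H]2Oc3c(OC)cc(Br)cc3[C@@H]2C=O)cc(OC)c1O[Si](C)(C)C(C)(C)C
F13 | step 12 | (2R,3R)-trans-5-bromo-2-(4-tert-butyldimethylsilyloxy-3,5-dimethoxyphenyl)-7-methoxy-2,3-dihydrobenzofuran-3-carbaldehyde | COc1cc([C@@H]2Oc3c(OC)cc(Br)cc3[C@H]2C=O)cc(OC)c1O[Si](C)(C)C(C)(C)C
A1 | alternative 1 | 4-[(2R,3S)-5-bromo-3-(hydroxymethyl)-7-methoxy-2,3-dihydrobenzofuran-2-yl]-2,6-dimethoxyphenol | COc1cc([C@@H]2Oc3c(OC)cc(Br)cc3[C@H]2CO)cc(OC)c1O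
A2 | alternative 1 | (2S)-2-(5-bromo-2-hydroxy-3-methoxyphenyl)-1-(4-hydroxy-3,5-dimethoxyphenyl)propane-1,3-diol, either carbinol epimer | COc1cc(C(O)[C@H](CO)c2cc(Br)cc(OC)c2O)cc(OC)c1O
A3 | alternative 2 | (2R,3S)-2-[4-(tert-butyldimethylsilyloxy)-3,5-dimethoxyphenyl]-7-methoxy-3-[(2,2,6,6-tetramethylpiperidin-1-yloxy)methyl]-2,3-dihydrobenzofuran-5-carbaldehyde | COc1cc([C@@H]2Oc3c(OC)cc(C=O)cc3[C@H]2CON4C(C)(C)CCCC4(C)C)cc(OC)c1O[Si](C)(C)C(C)(C)C
A4 | alternative 2 | 3-iodo-5-methoxy-4-{[(1R)-1-(4-tert-butyldimethylsilyloxy-3,5-dimethoxyphenyl)prop-2-en-1-yl]oxy}benzaldehyde | COc1cc(C=O)cc(I)c1O[C@H](C=C)c1cc(OC)c(O[Si](C)(C)C(C)(C)C)c(OC)c1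
A5 | alternative 3 | methyl (2R,3R)-trans-5-bromo-2-[4-(tert-butyldimethylsilyloxy)-3,5-dimethoxyphenyl]-7-methoxy-2,3-dihydrobenzofuran-3-carboxylate | COc1cc([C@@H]2Oc3c(OC)cc(Br)cc3[C@H]2C(=O)OC)cc(OC)c1O[Si](C)(C)C(C)(C)C
A6 | alternative 3 | methyl 2-{5-bromo-3-methoxy-2-[4-(tert-butyldimethylsilyloxy)-3,5-dimethoxybenzyloxy]phenyl}-2-diazoacetate | COC(=O)C(=[N+]=[N-])c1cc(Br)cc(OC)c1OCc1cc(OC)c(O[Si](C)(C)C(C)(C)C)c(OC)c1
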